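**Assumptions (one line):** Dimethyl (R)-malate, syringyl alcohol, allyl bromide, benzyl bromide and 4-(benzyloxy)-3-methoxybenzyl bromide are purchasable. The target is the all-trans (1R,2S,3S) aryltetralin exactly as drawn.

## Retrosynthetic overview
1. The C1–C8a bond (the tetralin ring, formed last) comes from anodic oxidation of a syringyl phenol to its p-quinone methide. A tethered guaiacyl ether ring then closes onto it by 6-exo Friedel–Crafts attack. The precursor is a 2,3-bis(arylmethyl)butane-1,4-diol protected as its bis-benzyl ether.
2. That diol comes from a (2S,3S)-2,3-bis(arylmethyl)succinate made by two enolate benzylations.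
3. The first benzyl-bearing stereocentre (C3) is set from (R)-malate by Fráter–Seebach alkylation anti to the carbinol. The carbinol is then erased by deoxygenation.
4. The second centre (C2) is set by substrate-controlled benzylation next to C3. C1 is set by the cyclisation, trans to C2.

## Route

**Step 1**
Reactants: 1 dimethyl (R)-malate; 2 4-(benzyloxy)-3-methoxybenzyl bromide
Product: 3 dimethyl (2R,3S)-3-[(4-benzyloxy-3-methoxyphenyl)methyl]-2-hydroxysuccinate
Conditions: LDA (2.2 equiv), THF, −78 → −20 °C; then 2, −78 → 0 °C; NH4Cl(aq)
Reagents that add atoms: compound 2, COc1cc(CBr)ccc1OCc1ccccc1 (used as the reactant)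
Why: Fráter–Seebach alkylation of the chelated malate dianion puts the electrophile anti to the carbinol, which sets the benzyl-bearing carbon (C3 of the target) from the malate stereocentre.

**Step 2**
Reactants: 3; 4 phenyl chlorothionoformate
Product: 5 O-phenyl thionocarbonate of 3
Conditions: PhOC(S)Cl, pyridine, DMAP (cat.), CH2Cl2, 0 °C
Reagents that add atoms: phenyl chlorothionoformate, S=C(Cl)Oc1ccccc1
Why: This is the Barton–McCombie activation of the secondary alcohol. Mild, cold conditions avoid E1cB loss of the thionocarbonate, and no stereocentre is touched.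

**Step 3**
Reactants: 5
Product: 6 dimethyl (S)-2-[(4-benzyloxy-3-methoxyphenyl)methyl]succinate
Conditions: Bu3SnH, AIBN (cat.), toluene, 80 °C
Reagents that add atoms: none (hydrogen only)
Why: Barton–McCombie radical deoxygenation turns the carbinol carbon into CH2. Its stereocentre is erased, while the adjacent benzyl-bearing centre (now S) is untouched and carries the chirality forward.

**Step 4**
Reactants: 7 syringyl alcohol (4-hydroxy-3,5-dimethoxybenzyl alcohol); 8 allyl bromide
Product: 9 4-(allyloxy)-3,5-dimethoxybenzyl alcohol
Conditions: allyl bromide, K2CO3, acetone, reflux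
Reagents that add atoms: allyl bromide, C=CCBr
Why: Williamson etherification is selective for the acidic phenol over the benzylic alcohol. The allyl group is a phenol mask that survives LDA, LiAlH4 and NaH and is later removed by Pd(0).

**Step 5**
Reactants: 9; 10 carbon tetrabromide
Product: 11 4-(allyloxy)-3,5-dimethoxybenzyl bromide
Conditions: CBr4, PPh3, CH2Cl2, 0 °C → rt; use crude
Reagents that add atoms: CBr4, BrC(Br)(Br)Br
Why: Appel bromination converts the benzylic alcohol to the bromide under neutral conditions.

**Step 6**
Reactants: 6; 11
Product: 12 dimethyl (2S,3S)-2-[(4-allyloxy-3,5-dimethoxyphenyl)methyl]-3-[(4-benzyloxy-3-methoxyphenyl)methyl]succinate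
Conditions: LDA (1.05 equiv), THF, −78 °C; then 11 (1.2 equiv), DMPU, −78 → −40 °C
Reagents that add atoms: compound 11, COc1cc(CBr)cc(OC)c1OCC=C (used as the reactant)
Why: Enolate alkylation occurs at the unsubstituted CH2CO2Me, and the existing C3 benzyl group directs the electrophile to the face that gives the 2,3-dl (S,S) isomer. This is 1,2-induction, assumed at about 4:1 or better, and the minor diastereomer is removed by chromatography.

**Step 7**
Reactants: 12
Product: 13 (2S,3S)-2-[(4-allyloxy-3,5-dimethoxyphenyl)methyl]-3-[(4-benzyloxy-3-methoxyphenyl)methyl]butane-1,4-diol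
Conditions: LiAlH4, THF, 0 °C → rt
Reagents that add atoms: none (hydrogen only)
Why: Ester reduction gives the diol without touching the non-acidic stereocentres. Reducing here also removes the acidic ester α-C–H that would tautomerise the later quinone methide.

**Step 8**
Reactants: 13; 14 benzyl bromide
Product: 15 bis(benzyl ether) of 13
Conditions: NaH, BnBr, TBAI (cat.), DMF, 0 °C → rt
Reagents that add atoms: benzyl bromide, BrCc1ccccc1
Why: Williamson bis-O-benzylation stops the free hydroxyls from trapping the quinone methide as a tetrahydrofuran, and the benzyl groups are removed together with the ring-A benzyl in the last step.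

**Step 9**
Reactants: 15
Product: 16 phenol (free syringyl OH)
Conditions: Pd(PPh3)4 (5 mol%), K2CO3, MeOH, rt
Reagents that add atoms: none
Why: Tsuji–Trost deallylation frees only the syringyl phenol. That phenol is the oxidisable handle and is far easier to oxidise than the benzyl-protected guaiacyl arm.

**Step 10**
Reactants: 16
Product: 17 (1R,2S,3S)-1-(4-hydroxy-3,5-dimethoxyphenyl)-7-benzyloxy-6-methoxy-2,3-bis(benzyloxymethyl)-1,2,3,4-tetrahydronaphthalene
Conditions: constant-current electrolysis (4 mA, about 2.1 F/mol), undivided cell, RVC anode, Pt cathode, HFIP/CH2Cl2 (1:1), Bu4NBF4 (0.05 M), 0.02 M substrate, rt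
Reagents that add atoms: none (H2 is evolved at the cathode)
Why: Proposed new method: anodic oxidation of the 4-alkyl-2,6-dimethoxyphenol (E about +1.0 V, well below the guaiacyl ether) gives the phenoxyl radical and then the p-quinone methide by loss of the benzylic proton, and HFIP hydrogen-bonding activates it toward the tethered veratrole-type ring. That ring attacks in a 6-exo Friedel–Crafts step at the position para to its OMe through a chair-like transition state with C2 and C3 substituents equatorial, so the new aryl ends up trans to C2 (1R); the closest known reactions are anodic phenol–arene coupling in HFIP, DDQ-generated quinone-methide cyclisation of secoisolariciresinol-type lignans, and the biosynthetic secoisolariciresinol → cyclolariciresinol cyclisation.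

**Step 11**
Reactants: 17
Product: 18 target, (1R,2S,3S)-1-(4-hydroxy-3,5-dimethoxyphenyl)-6-methoxy-2,3-bis(hydroxymethyl)-1,2,3,4-tetrahydronaphthalen-7-ol
Conditions: H2 (1 atm), 10% Pd/C, EtOAc/EtOH, rt
Reagents that add atoms: none (hydrogen only)
Why: Hydrogenolysis removes the ring-A benzyl ether and both CH2OBn groups in one operation, and it leaves the stereocentres and the diarylmethine carbon intact.

## Compound list
1 | dimethyl (R)-malate | COC(=O)[C@H](O)CC(=O)OC | starting material
2 | 4-(benzyloxy)-3-methoxybenzyl bromide | COc1cc(CBr)ccc1OCc1ccccc1 | starting material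
3 | dimethyl (2R,3S)-3-(arylmethyl)-2-hydroxysuccinate | COC(=O)[C@H](O)[C@H](Cc1ccc(OCc2ccccc2)c(OC)c1)C(=O)OC | intermediate
4 | phenyl chlorothionoformate | S=C(Cl)Oc1ccccc1 | starting material
5 | O-phenyl thionocarbonate of 3 | COC(=O)[C@H](OC(=S)Oc1ccccc1)[C@H](Cc1ccc(OCc2ccccc2)c(OC)c1)C(=O)OC | intermediate
6 | dimethyl (S)-2-(arylmethyl)succinate | COC(=O)C[C@H](Cc1ccc(OCc2ccccc2)c(OC)c1)C(=O)OC | intermediate
7 | syringyl alcohol | COc1cc(CO)cc(OC)c1O | starting material
8 | allyl bromide | C=CCBr | starting material
9 | 4-(allyloxy)-3,5-dimethoxybenzyl alcohol | COc1cc(CO)cc(OC)c1OCC=C | intermediate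
10 | carbon tetrabromide | BrC(Br)(Br)Br | starting material
11 | 4-(allyloxy)-3,5-dimethoxybenzyl bromide | COc1cc(CBr)cc(OC)c1OCC=C | intermediate
12 | dimethyl (2S,3S)-2,3-bis(arylmethyl)succinate | COC(=O)[C@@H](Cc1cc(OC)c(OCC=C)c(OC)c1)[C@H](Cc1ccc(OCc2ccccc2)c(OC)c1)C(=O)OC | intermediate
13 | (2S,3S)-2,3-bis(arylmethyl)butane-1,4-diol | OC[C@@H](Cc1cc(OC)c(OCC=C)c(OC)c1)[C@H](Cc1ccc(OCc2ccccc2)c(OC)c1)CO | intermediate
14 | benzyl bromide | BrCc1ccccc1 | starting material
15 | bis(benzyl ether) of 13 | c1ccccc1COC[C@@H](Cc1cc(OC)c(OCC=C)c(OC)c1)[C@H](Cc1ccc(OCc2ccccc2)c(OC)c1)COCc1ccccc1 | intermediate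
16 | free syringyl phenol | c1ccccc1COC[C@@H](Cc1cc(OC)c(O)c(OC)c1)[C@H](Cc1ccc(OCc2ccccc2)c(OC)c1)COCc1ccccc1 | intermediate
17 | tris(benzyl ether) aryltetralin | COc1cc2c(cc1OCc1ccccc1)[C@@H](c1cc(OC)c(O)c(OC)c1)[C@H](COCc1ccccc1)[C@@H](COCc1ccccc1)C2 | intermediate
18 | target | COc1cc2c(cc1O)[C@@H](c1cc(OC)c(O)c(OC)c1)[C@H](CO)[C@@H](CO)C2 | target

## Totals
Total steps: 11. Longest linear sequence: 9 (steps 1, 2, 3, 6, 7, 8, 9, 10, 11).

## Three steps most likely to fail
1. **Step 10 (proposed new electrochemical cyclisation).** The quinone methide may over-oxidise, since the product has the same phenol and a tertiary benzylic C–H, or it may be trapped by HFIP or dimerise.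
   Fallback (known chemistry, different approach): install the C1 oxygen first. Form the aldol adduct of the enolate of 6 with 4-allyloxy-3,5-dimethoxybenzaldehyde and carry it through to the diaryl carbinol. Close the ring by acid-mediated Friedel–Crafts cyclisation (BF3·OEt2 or TFA), the classical aryltetralin-lignan closure. Then restore C2/C3 trans by α-epimerisation of the ester-bearing intermediate and finish by reduction and deprotection.
2. **Step 6 (second benzylation diastereoselectivity).** The 1,2-induction may be poor, which would give the meso-type diastereomer.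
   Fallback: hydrolyse 6 to the diacid, form the anhydride and reduce it with NaBH4 at the more hindered carbonyl to give the (S)-β-arylmethyl-γ-butyrolactone. Benzylate that lactone enolate, which is known to be strongly trans-selective, and reduce the resulting lactone with LiAlH4 to give diol 13.
3. **Step 3, with its precursor Step 2 (deoxygenation).** The activated α-oxygenated ester may eliminate to the benzylfumarate, which would destroy the C3 stereocentre.
   Fallback: replace the radical route with a two-electron sequence. Convert the alcohol to the α-iodide under Appel-type conditions (PPh3, I2, imidazole) and reduce it with Zn/AcOH. The carbinol stereochemistry does not matter because that carbon becomes CH2.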